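(The earlier runs and the new flask were computed for substances that don't exist.)

Which way of bringing the same charge together leaves the most links after 4.0 d?

| flask | first end groups | second end groups | protic impurity | remark | time |
|---|---|---|---|---|---|
| south-east | 0.077 M | 0.95 equiv | 0.077 M | run made earlier |  |
| south-west | 0.077 M | 0.47 equiv | 0.077 M | run made earlier |  |
| east | 0.077 M | 1.9 equiv | 0.077 M | run made earlier |  |
| north-west | 0.077 M | 0.95 equiv | 0.15 M | run made earlier |  |
| autumn | 0.077 M (fed, over 8.0 h) | 0.950 equiv | 0.0770 M | all else is in the flask from the start; the feed brings no volume worth counting | 4.0 d |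
| dusk | 0.077 M | 0.950 equiv | 0.0770 M | everything together at the start | 4.0 d |
| dawn | 0.077 M | 0.950 equiv (in portions, 5, over 3.0 d) | 0.0770 M | first portion at the start, last at 3.0 d | 4.0 d |
| summer | 0.077 M | 0.950 equiv (fed, over 3.0 d) | 0.0770 M | all else is in the flask from the start; the feed brings no volume worth counting | 4.0 d |
| spring | 0.077 M (fed, over 3.0 d) | 0.950 equiv | 0.0770 M | all else is in the flask from the start; the feed brings no volume worth counting | 4.0 d |

| run | time / d | links / % |
|---|---|---|
| south-east | 0.208 | 11 |
| south-east | 0.625 | 22 |
| south-east | 1.04 | 26 |
| south-east | 1.67 | 31 |
| south-east | 2.50 | 31 |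
| south-east | 3.00 | 28 |
| south-east | 4.00 | 30 |
| south-west | 0.333 | 8 |
| south-west | 0.625 | 13 |
| south-west | 1.04 | 18 |
| south-west | 1.25 | 18 |
| south-west | 1.67 | 18 |
| south-west | 2.08 | 20 |
| south-west | 2.50 | 20 |
| east | 0.208 | 23 |
| east | 0.333 | 29 |
| east | 0.417 | 28 |
| east | 0.625 | 33 |
| east | 1.04 | 38 |
| east | 1.67 | 40 |
| east | 2.50 | 42 |
| north-west | 0.500 | 18 |
| north-west | 1.04 | 22 |
| north-west | 1.25 | 22 |
| north-west | 2.08 | 24 |
| north-west | 2.50 | 22 |

(scatter of a reading: 1.5 percentage points)

1. the flask with the highest amount of links, in percent of the first end groups charged ("all alike" if they lie within 1.5 percentage points) (autumn / dusk / dawn / summer / spring / all alike)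
2. final links, as a percentage of the first end groups charged, in autumn
3. final links, as a percentage of the first end groups charged, in dusk
4. final links, as a percentage of the first end groups charged, in dawn
5. final links, as a percentage of the first end groups charged, in summer
6. final links, as a percentage of the first end groups charged, in spring



I read the rate and leave the concentrations aside. In the south-east run, the first reading gives the mean rate up to that time, which I take for the start rate, as a share of the first end groups charged:

r(start) = 11% / 0.208 d = 0.529 d⁻¹

The east run has twice the second end groups and its first reading, at the same time, is twice as high, so the rate follows c(second end groups). I take it to follow c(first end groups) too, though no run varies that.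

What slows it? Making links uses both partners, and at the last south-east reading of 30% that use by itself leaves these factors:

c(first end groups): 70.0% of its charge
c(second end groups): 68.4% of its charge
rate: 0.479 of r(start), or 0.253 d⁻¹

Yet the south-east readings stay flat within their scatter from 1.67 d on. Something further slows the rate: a back step (thermodynamic control) or a loss of the partners (kinetic control). I can't part these by eye from the curves, so I reckon with the loss, which makes the path matter. Joining the two ends:

τ = 30% / 0.529 d⁻¹ = 0.567 d

I call this the link window, the time that rate, held steady, takes to make the links of that last reading. Spring's feed lasts 5.29 windows, and autumn's 0.588. So I expect dusk ahead, autumn near it and the slow feeds well down.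

The forecast differs and gives all alike: autumn 30%, dusk 30%, dawn 29.8%, summer 29.7%, spring 29.7%. Its ground: “The plateau is about 30% and does not depend on path.”

The highest flask is dusk: autumn 26.3%, dusk 31.5%, dawn 25.4%, summer 24.5%, spring 13.2%.

    first end groups + second end groups → links + by-product (k = 0.00947 M⁻¹ min⁻¹)
    2 second end groups → homo dimer (k = 0.0136 M⁻¹ min⁻¹)
    first end groups + protic impurity → quenched substrate (k = 0.00711 M⁻¹ min⁻¹)

In spring, half of the homo dimer turnover is done by 0.247 d, inside the link window of 0.567 d, while half of the link-making turnover takes until 1.52 d. Spring, fed over 5.29 windows, ends 18 percentage points below dusk. Autumn, fed over 0.588 windows, ends 5.2 points below dusk.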